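## Plan

1. Numbering: oxolane O1, C2 (catechol carbon), C3 (bears C9H2OH), C4 (tertiary carbinol carrying the 3,4-dimethoxybenzyl arm), C5. The array O–C2–C3–C4–O is a 1,3-dioxygenated, aldol-type unit, so C2–C3 and C4–O can be formed together across a C3=C4 alkene by an aryl nitrile oxide, the 2-isoxazoline acting as a masked aldol.
2. Retrosynthesis: cut O1–C5 (ether closure); take C2 back to the ketone and the ketone/C4–OH pair back to the isoxazoline N–O bond; cut C2–C3 and C4–O together (nitrile oxide + E-allylic alcohol); cut C3=C4 (Wittig).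
3. Forward: Wittig olefination and ester reduction give the E-allylic alcohol; the aldehyde gives the hydroximoyl chloride; the cycloaddition closes the temporary isoxazoline (first ring); N–O cleavage reopens it; ketone reduction and Williamson closure build the oxolane (second ring); two deprotections finish.
4. Stereochemistry: C4 from tartrate-controlled face selection in the cycloaddition; C3 from the E alkene through suprafacial addition; C2 from zinc-chelate-controlled hydride addition, carried into the ring with retention.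

Key step: step 6

Assumption: the face selectivity known for simple allylic alcohols with Et2Zn/(R,R)-diisopropyl tartrate (R at the oxygen-bearing carbon) is taken to hold for the 2,3-disubstituted allylic alcohol 7; if the sense were opposite, the (S,S)-tartrate would be used.
Remark: locants C2–C5 and C9 follow the oxolane numbering of the plan in every step; Zn(BH4)2 is used as a preformed ethereal solution.

## Route

Step 1
Reactants: 1 ethyl (triphenylphosphoranylidene)acetate; 2 3,4-dimethoxybenzyl bromide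
Product: 4 ethyl 3-(3,4-dimethoxyphenyl)-2-(triphenylphosphoranylidene)propanoate, via phosphonium bromide 3 (not isolated)
Conditions: EtOAc, reflux; then aq. NaOH, CH2Cl2, rt
Reagents that add atoms: none
Why: C-alkylation of the ester-stabilised ylide by the reactive benzylic bromide gives the phosphonium salt, whose acidic α-hydrogen is removed by aqueous base to give the new stabilised ylide (ylide alkylation).

Step 2
Reactants: 4 ethyl 3-(3,4-dimethoxyphenyl)-2-(triphenylphosphoranylidene)propanoate; 5 (tert-butyldimethylsilyloxy)acetaldehyde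
Product: 6 ethyl (E)-4-[(tert-butyldimethylsilyl)oxy]-2-(3,4-dimethoxybenzyl)but-2-enoate
Conditions: toluene, 80 °C
Reagents that add atoms: none
Why: Wittig olefination with an α-substituted, ester-stabilised ylide places the ester trans to the aldehyde-derived CH2OTBS group and should give the E trisubstituted alkene whose geometry later fixes the C3/C4 relationship.

Step 3
Reactants: 6 ethyl (E)-4-[(tert-butyldimethylsilyl)oxy]-2-(3,4-dimethoxybenzyl)but-2-enoate
Product: 7 (E)-4-[(tert-butyldimethylsilyl)oxy]-2-(3,4-dimethoxybenzyl)but-2-en-1-ol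
Conditions: i-Bu2AlH (DIBAL-H), CH2Cl2, −78 °C; aq. potassium sodium tartrate
Reagents that add atoms: none
Why: 1,2-reduction of the conjugated ester by the aluminium hydride at low temperature gives the allylic alcohol without touching the alkene geometry or the silyl ether.

Step 4
Reactants: 8 3,4-bis(benzyloxy)benzaldehyde
Product: 9 (E)-3,4-bis(benzyloxy)benzaldehyde oxime
Conditions: NH2OH·HCl, NaOAc, EtOH/H2O, rt
Reagents that add atoms: hydroxylamine hydrochloride, Cl.NO
Why: Condensation of the aldehyde with hydroxylamine gives the aldoxime (oxime formation), the E isomer being the favoured one for aryl aldoximes.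

Step 5
Reactants: 9 (E)-3,4-bis(benzyloxy)benzaldehyde oxime
Product: 10 (Z)-3,4-bis(benzyloxy)-N-hydroxybenzimidoyl chloride
Conditions: NCS, DMF, rt
Reagents that add atoms: N-chlorosuccinimide, O=C1CCC(=O)N1Cl
Why: Electrophilic chlorination of the aldoxime carbon by NCS (through the C-chloro nitroso tautomer) gives the hydroximoyl chloride, the usual bench-stable nitrile oxide precursor.

Step 6
Reactants: 7 (E)-4-[(tert-butyldimethylsilyl)oxy]-2-(3,4-dimethoxybenzyl)but-2-en-1-ol; 10 (Z)-3,4-bis(benzyloxy)-N-hydroxybenzimidoyl chloride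
Product: 13 [(4S,5R)-3-[3,4-bis(benzyloxy)phenyl]-4-{[(tert-butyldimethylsilyl)oxy]methyl}-5-(3,4-dimethoxybenzyl)-4,5-dihydro-1,2-oxazol-5-yl]methanol, via ethylzinc alkoxide 11 (not isolated), via nitrile oxide 12 (not isolated)
Conditions: Et2Zn (2.2 equiv), (R,R)-diisopropyl tartrate (1.1 equiv), CHCl3, 1,4-dioxane (additive), 0 °C; 10 in CHCl3 added slowly
Reagents that add atoms: none
Why: Et2Zn turns 7 into ethylzinc alkoxide 11 and, with the tartrate and a second zinc, forms a tartrate-bridged dizinc assembly on which 10 is dehydrochlorinated to nitrile oxide 12, so that dipole and dipolarophile meet on one template and combine in a concerted, suprafacial [3+2] cycloaddition (closest known reaction type: zinc/tartrate-mediated asymmetric nitrile oxide cycloaddition to allylic alcohols, and its magnesium-alkoxide-directed variant). The isoxazoline ring closes in this single intermolecular pericyclic event, C2–C3 and C4–O being formed together. C4 (the quaternary O-bearing carbon, 5R in the isoxazoline) is set by the (R,R)-tartrate, which exposes one alkene face of the zinc-bound alkoxide, and C3 (4S in the isoxazoline) follows from the E geometry, because suprafacial addition keeps the benzyl arm and the CH2OTBS group cis on the new ring. The step needs regioselectivity (dipole oxygen to C4, dipole carbon to C3), which the zinc bridge between the alkoxide and the dipole oxygen secures and which the normal preference of the dipole oxygen for the more substituted alkene carbon reinforces. It also needs the cycloaddition to outrun dimerisation of 12 to the furoxan, which slow addition of 10 and the rate gain of the metal-templated pathway should provide.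

Step 7
Reactants: 13 [(4S,5R)-3-[3,4-bis(benzyloxy)phenyl]-4-{[(tert-butyldimethylsilyl)oxy]methyl}-5-(3,4-dimethoxybenzyl)-4,5-dihydro-1,2-oxazol-5-yl]methanol
Product: 14 [(4S,5R)-3-[3,4-bis(benzyloxy)phenyl]-4-{[(tert-butyldimethylsilyl)oxy]methyl}-5-(3,4-dimethoxybenzyl)-4,5-dihydro-1,2-oxazol-5-yl]methyl 4-methylbenzenesulfonate
Conditions: TsCl, Et3N, DMAP (cat.), CH2Cl2, 0 °C to rt
Reagents that add atoms: 4-methylbenzenesulfonyl chloride (TsCl), Cc1ccc(S(=O)(=O)Cl)cc1
Why: Sulfonylation of the only free hydroxyl makes C5 the electrophile for the later ether closure and, done at this stage, keeps the C5 oxygen from trapping the ketone of step 8 as a lactol, so that the ketone stays open for chelate-controlled reduction.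

Step 8
Reactants: 14 [(4S,5R)-3-[3,4-bis(benzyloxy)phenyl]-4-{[(tert-butyldimethylsilyl)oxy]methyl}-5-(3,4-dimethoxybenzyl)-4,5-dihydro-1,2-oxazol-5-yl]methyl 4-methylbenzenesulfonate
Product: 16 (2R,3S)-4-[3,4-bis(benzyloxy)phenyl]-3-{[(tert-butyldimethylsilyl)oxy]methyl}-2-(3,4-dimethoxybenzyl)-2-hydroxy-4-oxobutyl 4-methylbenzenesulfonate, via hydroxy imine 15 (not isolated)
Conditions: Mo(CO)6, MeCN/H2O (10:1), 80 °C
Reagents that add atoms: water, O
Why: Reductive N–O cleavage of the 2-isoxazoline by zerovalent molybdenum gives hydroxy imine 15, which water hydrolyses in the flask to the β-hydroxy ketone, unmasking the aldol under neutral conditions that should leave the α-stereocentre C3, the silyl ether and the sulfonate alone.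

Step 9
Reactants: 16 (2R,3S)-4-[3,4-bis(benzyloxy)phenyl]-3-{[(tert-butyldimethylsilyl)oxy]methyl}-2-(3,4-dimethoxybenzyl)-2-hydroxy-4-oxobutyl 4-methylbenzenesulfonate
Product: 17 (2R,3R,4R)-4-[3,4-bis(benzyloxy)phenyl]-3-{[(tert-butyldimethylsilyl)oxy]methyl}-2-(3,4-dimethoxybenzyl)-2,4-dihydroxybutyl 4-methylbenzenesulfonate
Conditions: Zn(BH4)2, Et2O, −20 °C; aq. NH4Cl
Reagents that add atoms: none
Why: Chelation-controlled ketone reduction, in which zinc bridges the ketone oxygen and the C4 hydroxyl in a six-membered chelate whose one face carries both the C3 CH2OTBS group and the C4 benzyl group, so that hydride should add from the other face and give the R carbinol at C2 (C2–OH syn to C9), the bulky silyl ether on O9 not competing for zinc.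

Step 10
Reactants: 17 (2R,3R,4R)-4-[3,4-bis(benzyloxy)phenyl]-3-{[(tert-butyldimethylsilyl)oxy]methyl}-2-(3,4-dimethoxybenzyl)-2,4-dihydroxybutyl 4-methylbenzenesulfonate
Product: 18 (3R,4R,5R)-5-[3,4-bis(benzyloxy)phenyl]-4-{[(tert-butyldimethylsilyl)oxy]methyl}-3-(3,4-dimethoxybenzyl)oxolan-3-ol
Conditions: KOtBu, THF, 0 °C to rt
Reagents that add atoms: none
Why: Intramolecular Williamson etherification (5-exo-tet) of the C2 alkoxide onto the primary sulfonate forms O1–C5 without breaking a bond at any stereocentre, so C2, C3 and C4 pass unchanged into the ring, and a competing attack of the tertiary C4 alkoxide on C5 would be reopened at that same primary carbon by the C2 alkoxide and end in the same product.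

Step 11
Reactants: 18 (3R,4R,5R)-5-[3,4-bis(benzyloxy)phenyl]-4-{[(tert-butyldimethylsilyl)oxy]methyl}-3-(3,4-dimethoxybenzyl)oxolan-3-ol
Product: 19 (3R,4R,5R)-5-[3,4-bis(benzyloxy)phenyl]-3-(3,4-dimethoxybenzyl)-4-(hydroxymethyl)oxolan-3-ol
Conditions: TBAF, THF, 0 °C to rt
Reagents that add atoms: none
Why: Fluoride-mediated desilylation, driven by the Si–F bond, frees the C9 primary alcohol without touching the benzyl ethers or the oxolane.

Step 12
Reactants: 19 (3R,4R,5R)-5-[3,4-bis(benzyloxy)phenyl]-3-(3,4-dimethoxybenzyl)-4-(hydroxymethyl)oxolan-3-ol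
Product: 20 4-[(2R,3R,4R)-4-(3,4-dimethoxybenzyl)-4-hydroxy-3-(hydroxymethyl)oxolan-2-yl]benzene-1,2-diol
Conditions: H2 (1 atm), 10% Pd/C, EtOAc/MeOH, rt
Reagents that add atoms: none
Why: Catalytic hydrogenolysis cleaves the two aryl benzyl ethers much faster than the cyclic benzylic C2–O1 ether, so that stopping after two equivalents of H2 should leave the oxolane and all three stereocentres untouched.

## Compound list

1 | ethyl (triphenylphosphoranylidene)acetate | CCOC(=O)C=P(c1ccccc1)(c1ccccc1)c1ccccc1 | starting material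
2 | 3,4-dimethoxybenzyl bromide | COc1ccc(CBr)cc1OC | starting material
3 | [3-(3,4-dimethoxyphenyl)-1-ethoxy-1-oxopropan-2-yl]triphenylphosphonium bromide | CCOC(=O)C(Cc1ccc(OC)c(OC)c1)[P+](c1ccccc1)(c1ccccc1)c1ccccc1.[Br-] | intermediate (not isolated)
4 | ethyl 3-(3,4-dimethoxyphenyl)-2-(triphenylphosphoranylidene)propanoate | CCOC(=O)C(Cc1ccc(OC)c(OC)c1)=P(c1ccccc1)(c1ccccc1)c1ccccc1 | intermediate
5 | (tert-butyldimethylsilyloxy)acetaldehyde | O=CCO[Si](C)(C)C(C)(C)C | starting material
6 | ethyl (E)-4-[(tert-butyldimethylsilyl)oxy]-2-(3,4-dimethoxybenzyl)but-2-enoate | CCOC(=O)/C(Cc1ccc(OC)c(OC)c1)=C/CO[Si](C)(C)C(C)(C)C | intermediate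
7 | (E)-4-[(tert-butyldimethylsilyl)oxy]-2-(3,4-dimethoxybenzyl)but-2-en-1-ol | OC/C(Cc1ccc(OC)c(OC)c1)=C/CO[Si](C)(C)C(C)(C)C | intermediate
8 | 3,4-bis(benzyloxy)benzaldehyde | O=Cc1ccc(OCc2ccccc2)c(OCc2ccccc2)c1 | starting material
9 | (E)-3,4-bis(benzyloxy)benzaldehyde oxime | O/N=C/c1ccc(OCc2ccccc2)c(OCc2ccccc2)c1 | intermediate
10 | (Z)-3,4-bis(benzyloxy)-N-hydroxybenzimidoyl chloride | O/N=C(\Cl)c1ccc(OCc2ccccc2)c(OCc2ccccc2)c1 | intermediate
11 | ethylzinc alkoxide of 7 | CC[Zn]OC/C(Cc1ccc(OC)c(OC)c1)=C/CO[Si](C)(C)C(C)(C)C | intermediate (not isolated)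
12 | 3,4-bis(benzyloxy)benzonitrile oxide | [O-][N+]#Cc1ccc(OCc2ccccc2)c(OCc2ccccc2)c1 | intermediate (not isolated)
13 | [(4S,5R)-3-[3,4-bis(benzyloxy)phenyl]-4-{[(tert-butyldimethylsilyl)oxy]methyl}-5-(3,4-dimethoxybenzyl)-4,5-dihydro-1,2-oxazol-5-yl]methanol | COc1ccc(C[C@@]2(CO)ON=C(c3ccc(OCc4ccccc4)c(OCc4ccccc4)c3)[C@H]2CO[Si](C)(C)C(C)(C)C)cc1OC | intermediate
14 | [(4S,5R)-3-[3,4-bis(benzyloxy)phenyl]-4-{[(tert-butyldimethylsilyl)oxy]methyl}-5-(3,4-dimethoxybenzyl)-4,5-dihydro-1,2-oxazol-5-yl]methyl 4-methylbenzenesulfonate | COc1ccc(C[C@@]2(COS(=O)(=O)c3ccc(C)cc3)ON=C(c3ccc(OCc4ccccc4)c(OCc4ccccc4)c3)[C@H]2CO[Si](C)(C)C(C)(C)C)cc1OC | intermediate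
15 | (2R,3S)-4-[3,4-bis(benzyloxy)phenyl]-3-{[(tert-butyldimethylsilyl)oxy]methyl}-2-(3,4-dimethoxybenzyl)-2-hydroxy-4-iminobutyl 4-methylbenzenesulfonate | COc1ccc(C[C@@](COS(=O)(=O)c2ccc(C)cc2)(O)[C@H](CO[Si](C)(C)C(C)(C)C)C(=N)c2ccc(OCc3ccccc3)c(OCc3ccccc3)c2)cc1OC | intermediate (not isolated)
16 | (2R,3S)-4-[3,4-bis(benzyloxy)phenyl]-3-{[(tert-butyldimethylsilyl)oxy]methyl}-2-(3,4-dimethoxybenzyl)-2-hydroxy-4-oxobutyl 4-methylbenzenesulfonate | COc1ccc(C[C@@](COS(=O)(=O)c2ccc(C)cc2)(O)[C@H](CO[Si](C)(C)C(C)(C)C)C(=O)c2ccc(OCc3ccccc3)c(OCc3ccccc3)c2)cc1OC | intermediate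
17 | (2R,3R,4R)-4-[3,4-bis(benzyloxy)phenyl]-3-{[(tert-butyldimethylsilyl)oxy]methyl}-2-(3,4-dimethoxybenzyl)-2,4-dihydroxybutyl 4-methylbenzenesulfonate | COc1ccc(C[C@@](COS(=O)(=O)c2ccc(C)cc2)(O)[C@H](CO[Si](C)(C)C(C)(C)C)[C@@H](O)c2ccc(OCc3ccccc3)c(OCc3ccccc3)c2)cc1OC | intermediate
18 | (3R,4R,5R)-5-[3,4-bis(benzyloxy)phenyl]-4-{[(tert-butyldimethylsilyl)oxy]methyl}-3-(3,4-dimethoxybenzyl)oxolan-3-ol | COc1ccc(C[C@]2(O)CO[C@@H](c3ccc(OCc4ccccc4)c(OCc4ccccc4)c3)[C@H]2CO[Si](C)(C)C(C)(C)C)cc1OC | intermediate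
19 | (3R,4R,5R)-5-[3,4-bis(benzyloxy)phenyl]-3-(3,4-dimethoxybenzyl)-4-(hydroxymethyl)oxolan-3-ol | COc1ccc(C[C@]2(O)CO[C@@H](c3ccc(OCc4ccccc4)c(OCc4ccccc4)c3)[C@H]2CO)cc1OC | intermediate
20 | 4-[(2R,3R,4R)-4-(3,4-dimethoxybenzyl)-4-hydroxy-3-(hydroxymethyl)oxolan-2-yl]benzene-1,2-diol | COc1ccc(C[C@]2(O)CO[C@@H](c3ccc(O)c(O)c3)[C@H]2CO)cc1OC | target

## Step count and risks

Total steps: 12. Longest linear sequence: 10 steps (steps 1–3 and 6–12).

Steps most likely to fail:

1. Step 6. The trisubstituted alkene may add too slowly, so that the nitrile oxide dimerises, or the tartrate may discriminate the two alkene faces poorly. The fallback sets out from 7 and 10 and returns at 13. Compound 7 is converted with EtMgBr in CH2Cl2 at 0 °C into its bromomagnesium alkoxide F1, and 10 is added together with a second equivalent of magnesium alkoxide base (from i-PrOH and EtMgBr), which regenerates 12. The magnesium-alkoxide-directed cycloaddition needs no chiral ligand and should give racemic isoxazoline F2 with the same regiochemistry and relative configuration. Esterification with (S)-naproxen (EDC·HCl, DMAP, CH2Cl2) should give the diastereomeric (4S,5R) naproxen ester F3 and (4R,5S) naproxen ester F4, to be separated by chromatography or crystallisation. Methanolysis of F3 (K2CO3, MeOH) returns 13 as a single enantiomer.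

2. Step 9. Part of the reduction may run through the open, non-chelated ketone, which would erode the face selectivity at C2.

3. Step 8. The imine nitrogen set free on N–O cleavage may displace the primary sulfonate, closing a five-membered cyclic imine before hydrolysis. The fallback sets out from 13 and returns at 17; it carries the C5 oxygen as an ester and installs the sulfonate only after the ketone is reduced. Ac2O, pyridine and DMAP give acetate F5. Mo(CO)6 in wet MeCN gives acetoxy ketone F6. Zn(BH4)2 in Et2O gives diol acetate F7. K2CO3 in MeOH gives triol F8. Sulfonylation catalysed by Bu2SnO (TsCl, Et3N, CH2Cl2), selective for the primary hydroxyl of the 1,2-diol, gives 17.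

## Further compounds

F1 | step 6 | bromomagnesium alkoxide of 7 | Br[Mg]OC/C(Cc1ccc(OC)c(OC)c1)=C/CO[Si](C)(C)C(C)(C)C
F2 | step 6 | racemic (4S*,5R*) isoxazoline, both enantiomers of 13 | COc1ccc(C[C@@]2(CO)ON=C(c3ccc(OCc4ccccc4)c(OCc4ccccc4)c3)[C@H]2CO[Si](C)(C)C(C)(C)C)cc1OC.COc1ccc(C[C@]2(CO)ON=C(c3ccc(OCc4ccccc4)c(OCc4ccccc4)c3)[C@@H]2CO[Si](C)(C)C(C)(C)C)cc1OC
F3 | step 6 | [(4S,5R)-3-[3,4-bis(benzyloxy)phenyl]-4-{[(tert-butyldimethylsilyl)oxy]methyl}-5-(3,4-dimethoxybenzyl)-4,5-dihydro-1,2-oxazol-5-yl]methyl (2S)-2-(6-methoxynaphthalen-2-yl)propanoate | COc1ccc(C[C@@]2(COC(=O)[C@@H](C)c3ccc4cc(OC)ccc4c3)ON=C(c3ccc(OCc4ccccc4)c(OCc4ccccc4)c3)[C@H]2CO[Si](C)(C)C(C)(C)C)cc1OC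
F4 | step 6 | [(4R,5S)-3-[3,4-bis(benzyloxy)phenyl]-4-{[(tert-butyldimethylsilyl)oxy]methyl}-5-(3,4-dimethoxybenzyl)-4,5-dihydro-1,2-oxazol-5-yl]methyl (2S)-2-(6-methoxynaphthalen-2-yl)propanoate | COc1ccc(C[C@]2(COC(=O)[C@@H](C)c3ccc4cc(OC)ccc4c3)ON=C(c3ccc(OCc4ccccc4)c(OCc4ccccc4)c3)[C@@H]2CO[Si](C)(C)C(C)(C)C)cc1OC
F5 | step 8 | [(4S,5R)-3-[3,4-bis(benzyloxy)phenyl]-4-{[(tert-butyldimethylsilyl)oxy]methyl}-5-(3,4-dimethoxybenzyl)-4,5-dihydro-1,2-oxazol-5-yl]methyl acetate | COc1ccc(C[C@@]2(COC(C)=O)ON=C(c3ccc(OCc4ccccc4)c(OCc4ccccc4)c3)[C@H]2CO[Si](C)(C)C(C)(C)C)cc1OC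
F6 | step 8 | (2R,3S)-4-[3,4-bis(benzyloxy)phenyl]-3-{[(tert-butyldimethylsilyl)oxy]methyl}-2-(3,4-dimethoxybenzyl)-2-hydroxy-4-oxobutyl acetate | COc1ccc(C[C@@](COC(C)=O)(O)[C@H](CO[Si](C)(C)C(C)(C)C)C(=O)c2ccc(OCc3ccccc3)c(OCc3ccccc3)c2)cc1OC
F7 | step 8 | (2R,3R,4R)-4-[3,4-bis(benzyloxy)phenyl]-3-{[(tert-butyldimethylsilyl)oxy]methyl}-2-(3,4-dimethoxybenzyl)-2,4-dihydroxybutyl acetate | COc1ccc(C[C@@](COC(C)=O)(O)[C@H](CO[Si](C)(C)C(C)(C)C)[C@@H](O)c2ccc(OCc3ccccc3)c(OCc3ccccc3)c2)cc1OC
F8 | step 8 | (2R,3R,4R)-4-[3,4-bis(benzyloxy)phenyl]-3-{[(tert-butyldimethylsilyl)oxy]methyl}-2-(3,4-dimethoxybenzyl)butane-1,2,4-triol | COc1ccc(C[C@@](CO)(O)[C@H](CO[Si](C)(C)C(C)(C)C)[C@@H](O)c2ccc(OCc3ccccc3)c(OCc3ccccc3)c2)cc1OC
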